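The quinone ring (C1=O, C2 bearing the chroman, C3–H, C4=O, C5–OMe, C6–OMe) is disconnected into dimethyl squarate and an alkyne: C4–C5–C6–C1 with both carbonyls and both methoxy groups is the squarate carbon chain, C2 and C3 are the sp carbons of (S)-3-ethynyl-6,7-dimethoxychroman. The key step is a strain-driven Moore rearrangement: the 4-alkynyl-4-hydroxycyclobutenone from these two halves opens thermally to an alkynyl vinylketene, which closes the six-membered ring through the new C1–C2 bond and emerges directly as the quinone, the carbinol hydrogen becoming C3–H. The chroman stereocentre, set earlier by asymmetric hydrogenation, is only a propargylic spectator.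

Key step: step 7

Remark (assumption): the sense of induction of the Ir–PHOX catalyst on allylic alcohol 4 in step 3 is not predicted here; the ligand antipode that delivers (S)-5 (both antipodes are commercial) is to be fixed by a small-scale test. The target as drawn has the (3S) configuration.

Step 1
Reactants: 1 2-hydroxy-4,5-dimethoxybenzaldehyde; 2 acrolein
Product: 3 6,7-dimethoxy-2H-chromene-3-carbaldehyde
Conditions: K2CO3 (cat.), 1,4-dioxane, reflux
Reagents that add atoms: none
Why: Base-mediated domino oxa-Michael addition of the phenoxide of 1 to acrolein followed by intramolecular aldol condensation onto the aryl aldehyde is the standard route from salicylaldehydes to 2H-chromene-3-carbaldehydes; no stereocentre is formed.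

Step 2
Reactants: 3 6,7-dimethoxy-2H-chromene-3-carbaldehyde
Product: 4 (6,7-dimethoxy-2H-chromen-3-yl)methanol
Conditions: NaBH4, CeCl3·7H2O, MeOH, 0 °C
Reagents that add atoms: none
Why: Luche reduction delivers hydride 1,2 to the enal and leaves the styrenyl C3=C4 bond untouched.

Step 3
Reactants: 4 (6,7-dimethoxy-2H-chromen-3-yl)methanol
Product: 5 [(3S)-6,7-dimethoxy-3,4-dihydro-2H-chromen-3-yl]methanol
Conditions: [Ir(cod)(tBu-PHOX)]BArF (1–2 mol %, ligand antipode per the remark), H2 (50 bar), CH2Cl2, rt
Reagents that add atoms: none
Why: Iridium-catalysed asymmetric hydrogenation of a trisubstituted allylic alcohol, here the cyclic analogue of (E)-2-methyl-3-arylprop-2-en-1-ol (a standard substrate class for Ir–N,P catalysts), should set the C3 stereocentre by catalyst-controlled facial delivery of H2.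

Step 4
Reactants: 5 [(3S)-6,7-dimethoxy-3,4-dihydro-2H-chromen-3-yl]methanol
Product: 6 (3R)-6,7-dimethoxy-3,4-dihydro-2H-chromene-3-carbaldehyde
Conditions: Dess–Martin periodinane, CH2Cl2, 0 °C → rt; crude aldehyde used at once
Reagents that add atoms: none
Why: Dess–Martin oxidation stops at the aldehyde under non-basic conditions, so the α-stereocentre should not be enolised (the descriptor becomes R only because CHO now outranks C2 in the CIP order).

Step 5
Reactants: 6 (3R)-6,7-dimethoxy-3,4-dihydro-2H-chromene-3-carbaldehyde
Product: 7 (3S)-3-(2,2-dibromoethenyl)-6,7-dimethoxy-3,4-dihydro-2H-chromene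
Conditions: CBr4, PPh3, Zn dust, CH2Cl2, rt (ylide pre-formed); then 6, 0 °C → rt
Reagents that add atoms: carbon tetrabromide, BrC(Br)(Br)Br
Why: The Corey–Fuchs (Ramirez) dibromo-olefination is an essentially neutral Wittig reaction that is routinely applied to α-branched β-oxygenated aldehydes without epimerisation.

Step 6
Reactants: 7 (3S)-3-(2,2-dibromoethenyl)-6,7-dimethoxy-3,4-dihydro-2H-chromene; 8 dimethyl squarate (3,4-dimethoxycyclobut-3-ene-1,2-dione)
Product: 10 4-{[(3S)-6,7-dimethoxy-3,4-dihydro-2H-chromen-3-yl]ethynyl}-4-hydroxy-2,3-dimethoxycyclobut-2-en-1-one (mixture of both C4 epimers), via lithium acetylide 9 (not isolated)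
Conditions: n-BuLi (2.05 equiv), THF, −78 → 0 °C; then cannulated into 8 (1.2 equiv), THF, −78 °C; sat. aq. NH4Cl at −78 °C; neutral silica, kept cold
Reagents that add atoms: n-butyllithium, [Li]CCCC (supplies the lithium of 9; no atoms in 10)
Why: The second stage of the Corey–Fuchs sequence (Br/Li exchange, α-elimination with Fritsch–Buttenberg–Wiechell 1,2-hydrogen shift, deprotonation) gives acetylide 9, which adds 1,2 to one carbonyl of squarate 8 and should stop there because the alkoxide and the remaining vinylogous ester carbonyl are deactivated; the new carbinol centre forms without control and is erased in step 7.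

Step 7
Reactants: 10 4-{[(3S)-6,7-dimethoxy-3,4-dihydro-2H-chromen-3-yl]ethynyl}-4-hydroxy-2,3-dimethoxycyclobut-2-en-1-one
Product: 13 target, via alkynyl vinylketene 11 (not isolated), via aryl diradical 12 (not isolated)
Conditions: p-xylene (0.01 M, degassed), 138 °C (reflux), Ar; neutral work-up
Reagents that add atoms: none
Why: Heating should trigger conrotatory 4π-electrocyclic opening of the strained cyclobutenone (cleavage of the σ-bond between the carbonyl and carbinol carbons), the hydroxyl rotating outward so that the alkynyl group of vinylketene 11 points at the ketene; the ketene carbon then bonds to the distal alkyne carbon to give the aromatic diradical 12 (phenoxyl oxygen and adjacent σ-aryl radical), and transfer of the hydroxyl hydrogen to the radical carbon delivers the quinone without external oxidant. This is the Moore rearrangement of 4-alkynyl-4-hydroxycyclobutenones, a known reaction of 2,3-dialkoxy substrates with alkyl-substituted alkynes. The six-membered ring (four squarate carbons plus the two alkyne carbons) is closed in the 6-endo-dig mode between the ketene carbon and the distal alkyne carbon. No stereocentre is created: the carbinol centre of both epimers of 10 becomes the C4 carbonyl, and the chroman C3 centre is a propargylic spectator whose hydrogens are out of reach of the σ-radical except through strained four- or five-membered transition states. The selectivity needed is six- versus five-membered closure (5-exo-dig attack at the proximal alkyne carbon would lead to an alkylidenecyclopentenedione); the secondary alkyl substituent on the alkyne terminus, which does not stabilise a vinyl radical, should favour the quinone pathway, and high dilution suppresses intermolecular trapping of 12.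

Compound list
1 | 2-hydroxy-4,5-dimethoxybenzaldehyde | COc1cc(O)c(C=O)cc1OC | starting material
2 | acrolein | C=CC=O | starting material
3 | 6,7-dimethoxy-2H-chromene-3-carbaldehyde | O=CC1=Cc2cc(OC)c(OC)cc2OC1 | intermediate
4 | (6,7-dimethoxy-2H-chromen-3-yl)methanol | OCC1=Cc2cc(OC)c(OC)cc2OC1 | intermediate
5 | [(3S)-6,7-dimethoxy-3,4-dihydro-2H-chromen-3-yl]methanol | OC[C@H]1COc2cc(OC)c(OC)cc2C1 | intermediate
6 | (3R)-6,7-dimethoxy-3,4-dihydro-2H-chromene-3-carbaldehyde | O=C[C@H]1COc2cc(OC)c(OC)cc2C1 | intermediate
7 | (3S)-3-(2,2-dibromoethenyl)-6,7-dimethoxy-3,4-dihydro-2H-chromene | BrC(Br)=C[C@H]1COc2cc(OC)c(OC)cc2C1 | intermediate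
8 | dimethyl squarate (3,4-dimethoxycyclobut-3-ene-1,2-dione) | COC1=C(OC)C(=O)C1=O | starting material
9 | lithium [(3S)-6,7-dimethoxy-3,4-dihydro-2H-chromen-3-yl]acetylide | [Li]C#C[C@H]1COc2cc(OC)c(OC)cc2C1 | intermediate (not isolated)
10 | 4-{[(3S)-6,7-dimethoxy-3,4-dihydro-2H-chromen-3-yl]ethynyl}-4-hydroxy-2,3-dimethoxycyclobut-2-en-1-one, both C4 epimers | COC1=C(OC)C(O)(C#C[C@H]2COc3cc(OC)c(OC)cc3C2)C1=O | intermediate
11 | (3Z)-5-[(3S)-6,7-dimethoxychroman-3-yl]-3-hydroxy-1,2-dimethoxypent-1,3-dien-4-yn-1-ylidene ketone (alkynyl vinylketene, alkyne cis to the ketene) | O=C=C(OC)/C(OC)=C(/O)C#C[C@H]1COc2cc(OC)c(OC)cc2C1 | intermediate (not isolated)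
12 | 2-[(3S)-6,7-dimethoxychroman-3-yl]-4-hydroxy-5,6-dimethoxyphenoxyl-3-yl diradical | [O]c1c(OC)c(OC)c(O)[c]c1[C@H]2COc3cc(OC)c(OC)cc3C2 | intermediate (not isolated)
13 | 2-[(3S)-6,7-dimethoxy-3,4-dihydro-2H-chromen-3-yl]-5,6-dimethoxycyclohexa-2,5-diene-1,4-dione | COC1=C(OC)C(=O)C([C@H]2COc3cc(OC)c(OC)cc3C2)=CC1=O | target

Total step count: 7. Longest linear sequence: 7 steps (1 → 13).

Steps most likely to fail

1. Step 7 (key step). The ketene may close in the five-membered mode onto the proximal alkyne carbon, or the diradical may oligomerise. The product could also lose configuration at C3 through quinone/quinone-methide tautomerisation if base or prolonged heating is used. The fallback keeps the quinone ring as the last ring formed but replaces the diradical pathway by a closed-shell electrocyclic ring expansion. It sets out from aldehyde 6. Takai iodo-olefination (CHI3, CrCl2, THF, 0 °C) should give (3S)-3-[(E)-2-iodoethenyl]-6,7-dimethoxychroman F1. Iodine–lithium exchange (t-BuLi, 2 equiv, Et2O, −78 °C) gives the (E)-vinyllithium F2, which is added to dimethyl squarate 8 at −78 °C to give the 4-alkenyl-4-hydroxy-2,3-dimethoxycyclobutenone F3. Heating F3 in toluene (110 °C) should give, by ring opening, 6π-electrocyclisation and tautomerisation, the hydroquinone 5-[(3S)-6,7-dimethoxychroman-3-yl]-2,3-dimethoxybenzene-1,4-diol F4. Oxidation of F4 with Ag2O (Et2O, rt) comes back to the route at 13.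

2. Step 3. Facial discrimination may be insufficient, and the acidic cationic iridium hydride may ionise the electron-rich allylic alcohol, leading to C–O hydrogenolysis. The fallback moves the stereo-defining step to a carboxylate-directed ruthenium hydrogenation. It sets out from enal 3. Pinnick oxidation (NaClO2, NaH2PO4, 2-methyl-2-butene, t-BuOH/H2O) gives 6,7-dimethoxy-2H-chromene-3-carboxylic acid F5. Hydrogenation with Ru(OAc)2(BINAP) (H2, MeOH; ligand antipode chosen as in the remark) should give (3R)-6,7-dimethoxychroman-3-carboxylic acid F6, a crystalline acid whose enantiomeric purity can be upgraded by recrystallisation. Reduction with BH3·THF (0 °C → rt) comes back to the route at 5.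

3. Step 5. Configuration at C3 of aldehyde 6 may be partly lost, by enolisation or by reversible retro-oxa-Michael ring opening, during the comparatively slow ylide olefination in the presence of zinc and phosphonium salts. The fallback replaces the Wittig/carbenoid sequence by a low-temperature diazo homologation. It sets out from 6. Colvin rearrangement with lithiated trimethylsilyldiazomethane (TMSCHN2, n-BuLi, THF, −78 °C → rt) should give the terminal alkyne (3S)-3-ethynyl-6,7-dimethoxychroman F7 directly. Deprotonation with n-BuLi (1.0 equiv, THF, −78 °C) comes back to the route at acetylide 9, which is added to 8 as in step 6.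

Further compounds
F1 | step 7 | (3S)-3-[(E)-2-iodoethenyl]-6,7-dimethoxy-3,4-dihydro-2H-chromene | I/C=C/[C@H]1COc2cc(OC)c(OC)cc2C1
F2 | step 7 | (E)-2-[(3S)-6,7-dimethoxy-3,4-dihydro-2H-chromen-3-yl]ethenyllithium | [Li]/C=C/[C@H]1COc2cc(OC)c(OC)cc2C1
F3 | step 7 | 4-{(E)-2-[(3S)-6,7-dimethoxy-3,4-dihydro-2H-chromen-3-yl]ethenyl}-4-hydroxy-2,3-dimethoxycyclobut-2-en-1-one, both C4 epimers | COC1=C(OC)C(O)(/C=C/[C@H]2COc3cc(OC)c(OC)cc3C2)C1=O
F4 | step 7 | 5-[(3S)-6,7-dimethoxy-3,4-dihydro-2H-chromen-3-yl]-2,3-dimethoxybenzene-1,4-diol | COc1c(OC)c(O)c([C@H]2COc3cc(OC)c(OC)cc3C2)cc1O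
F5 | step 3 | 6,7-dimethoxy-2H-chromene-3-carboxylic acid | OC(=O)C1=Cc2cc(OC)c(OC)cc2OC1
F6 | step 3 | (3R)-6,7-dimethoxy-3,4-dihydro-2H-chromene-3-carboxylic acid | OC(=O)[C@H]1COc2cc(OC)c(OC)cc2C1
F7 | step 5 | (3S)-3-ethynyl-6,7-dimethoxy-3,4-dihydro-2H-chromene | C#C[C@H]1COc2cc(OC)c(OC)cc2C1
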